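The route rests on disconnecting C4–C5 and C9–C10 of the cis-fused decalin. One Lewis-acid epoxide–olefin cascade closes rings A and B and sets C4, C5, C9 and C10 together; it exploits the cis A/B fusion (H5 syn to C20), the axial C19 on C4 and the C8=C17 methylene, which correspond to a (Z)-C5=C10 olefin, an epoxide derived from a (Z)-allylic alcohol and an allylsilane. The precursor is an acyclic (2R,3S)-epoxide with C19–OTBDPS, the nerol-type (Z) olefin, a C8(CH2SiMe3)=C9 allylsilane with C7 cis to C11 and C12–OTBS; it is assembled by B-alkyl Suzuki coupling of two fragments.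

Key step: step 12

Remark: labdane numbering is used throughout (ring A C1–C5 and C10, ring B C5–C10, β = the face of C20); the C8=C9 olefin of the precursor is cis along the chain (C7 cis to C11) but (E) by the sequence rules because CH2SiMe3 outranks C7, and both asymmetric epoxidations need D-(−)-diethyl tartrate.

Step 1
Reactants: 1 neryl acetate
Product: 3 (2Z)-3-methyl-6-oxohex-2-en-1-yl acetate, via 6,7-epoxyneryl acetate 2 (not isolated)
Conditions: mCPBA, CH2Cl2, 0 °C; then H5IO6, THF–H2O, 0 °C
Reagents that add atoms: 3-chloroperoxybenzoic acid, OOC(=O)c1cccc(Cl)c1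
Why: The acetoxy group deactivates the neighbouring olefin, so the peracid should epoxidise the remote trisubstituted olefin selectively (Prilezhaev epoxidation), and periodic acid then cleaves the epoxide through its diol to the aldehyde (Malaprade-type cleavage) without touching the acetate or the (Z) olefin.

Step 2
Reactants: 3 (2Z)-3-methyl-6-oxohex-2-en-1-yl acetate; 4 ethyl 2-[bis(2,2,2-trifluoroethoxy)phosphoryl]propanoate
Product: 5 ethyl (2Z,6Z)-8-acetoxy-2,6-dimethylocta-2,6-dienoate
Conditions: KN(SiMe3)2, 18-crown-6, THF, −78 °C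
Reagents that add atoms: none
Why: Still–Gennari olefination, in which the electron-poor phosphonate eliminates rapidly from the kinetic adduct under dissociating conditions, should give the (2Z) enoate, so that the ester carbon (future C19) is cis to the chain.

Step 3
Reactants: 5 ethyl (2Z,6Z)-8-acetoxy-2,6-dimethylocta-2,6-dienoate
Product: 6 ethyl (2Z,6Z)-8-hydroxy-2,6-dimethylocta-2,6-dienoate
Conditions: K2CO3 (cat.), EtOH, 0 °C → rt
Reagents that add atoms: none
Why: Base-catalysed transesterification removes the reactive primary acetate, while exchange at the conjugated ethyl ester is degenerate in ethanol.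

Step 4
Reactants: 6 ethyl (2Z,6Z)-8-hydroxy-2,6-dimethylocta-2,6-dienoate
Product: 7 ethyl (2Z,6Z)-2,6-dimethyl-8-oxoocta-2,6-dienoate
Conditions: MnO2, CH2Cl2, 0 °C → rt
Reagents that add atoms: none
Why: MnO2 oxidises the allylic alcohol to the enal under neutral heterogeneous conditions, which should preserve the (Z) geometry of the future C5=C10 olefin (allylic oxidation).

Step 5
Reactants: 7 ethyl (2Z,6Z)-2,6-dimethyl-8-oxoocta-2,6-dienoate
Product: 8 ethyl (2Z,6Z)-2,6-dimethylnona-2,6,8-trienoate
Conditions: Ph3PCH3Br, NaN(SiMe3)2, THF, 0 °C; then 7, −78 → 0 °C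
Reagents that add atoms: methyltriphenylphosphonium bromide, C[P+](c1ccccc1)(c1ccccc1)c1ccccc1.[Br-]
Why: Wittig methylenation with the non-stabilised ylide is fast on the aldehyde at low temperature and leaves the enoate and both (Z) olefins unchanged; the new CH2 is C7.

Step 6
Reactants: 8 ethyl (2Z,6Z)-2,6-dimethylnona-2,6,8-trienoate
Product: 9 (2Z,6Z)-2,6-dimethylnona-2,6,8-trien-1-ol
Conditions: iBu2AlH, CH2Cl2, −78 → 0 °C
Reagents that add atoms: none
Why: iBu2AlH reduces the conjugated ester in 1,2 fashion to the allylic alcohol (hydride reduction) with retention of olefin geometry and no action on the diene.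

Step 7
Reactants: 9 (2Z,6Z)-2,6-dimethylnona-2,6,8-trien-1-ol
Product: 10 [(2R,3S)-2-methyl-3-[(3Z)-3-methylhexa-3,5-dien-1-yl]oxiran-2-yl]methanol
Conditions: Ti(OiPr)4 (cat.), D-(−)-diethyl tartrate (cat.), t-BuOOH, 4 Å MS, CH2Cl2, −20 °C
Reagents that add atoms: tert-butyl hydroperoxide, CC(C)(C)OO
Why: Sharpless asymmetric epoxidation is directed by the allylic hydroxyl, so only the C3=C4 olefin reacts, and the D-tartrate catalyst should deliver oxygen to the face that gives the (2R,3S) epoxide (reagent control), the cis relation of C19 and C2 coming from the (Z) olefin.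

Step 8
Reactants: 10 [(2R,3S)-2-methyl-3-[(3Z)-3-methylhexa-3,5-dien-1-yl]oxiran-2-yl]methanol
Product: 11 tert-butyl{[(2R,3S)-2-methyl-3-[(3Z)-3-methylhexa-3,5-dien-1-yl]oxiran-2-yl]methoxy}diphenylsilane
Conditions: TBDPSCl, imidazole, CH2Cl2, 0 °C → rt
Reagents that add atoms: tert-butyl(chloro)diphenylsilane, CC(C)(C)[Si](Cl)(c1ccccc1)c1ccccc1
Why: Imidazole-promoted silylation of the primary alcohol; the bulky, weakly basic silyl ether is chosen to disfavour chelation and participation of the C19 oxygen in the later Lewis-acid step.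

Step 9
Reactants: 12 3-[(tert-butyldimethylsilyl)oxy]propanal
Product: 13 tert-butyl[(4,4-dibromobut-3-en-1-yl)oxy]dimethylsilane
Conditions: CBr4, PPh3, 2,6-lutidine, CH2Cl2, 0 °C
Reagents that add atoms: carbon tetrabromide, BrC(Br)(Br)Br
Why: Dibromo-olefination of the aldehyde by the ylide formed from CBr4 and PPh3 (first stage of the Corey–Fuchs sequence, a Wittig-type reaction), with 2,6-lutidine buffering the medium so that the silyl ether survives; the new carbon is C8.

Step 10
Reactants: 13 tert-butyl[(4,4-dibromobut-3-en-1-yl)oxy]dimethylsilane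
Product: 14 {[(3Z)-4-bromo-5-(trimethylsilyl)pent-3-en-1-yl]oxy}(tert-butyl)dimethylsilane
Conditions: Me3SiCH2MgCl, ZnCl2, THF, 0 °C; then 13, PdCl2(DPEphos) (cat.), THF, 0 °C → rt
Reagents that add atoms: (trimethylsilyl)methylmagnesium chloride, C[Si](C)(C)C[Mg]Cl
Why: Negishi coupling of 1,1-dibromoalkenes is trans-selective because oxidative addition is faster at the less hindered C–Br bond trans to the alkyl chain, so CH2SiMe3 should enter trans to C11 and leave the bromide cis to C11, the wide-bite-angle ligand holding the reaction at mono-coupling.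

Step 11
Reactants: 11 tert-butyl{[(2R,3S)-2-methyl-3-[(3Z)-3-methylhexa-3,5-dien-1-yl]oxiran-2-yl]methoxy}diphenylsilane; 14 {[(3Z)-4-bromo-5-(trimethylsilyl)pent-3-en-1-yl]oxy}(tert-butyl)dimethylsilane
Product: 16 tert-butyl{[(2R,3S)-3-[(3Z,7E)-10-[(tert-butyldimethylsilyl)oxy]-3-methyl-7-[(trimethylsilyl)methyl]deca-3,7-dien-1-yl]-2-methyloxiran-2-yl]methoxy}diphenylsilane (the cyclisation precursor), via alkyl-9-BBN borane 15 (not isolated)
Conditions: 9-BBN, THF, 0 °C → rt; then 14, PdCl2(dppf) (cat.), AsPh3, Cs2CO3, DMF–THF–H2O, rt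
Reagents that add atoms: none
Why: 9-BBN adds anti-Markovnikov only to the monosubstituted terminus of the diene, and the primary alkylborane should undergo B-alkyl Suzuki–Miyaura coupling with the vinyl bromide with retention of geometry, so C7 ends cis to C11, while epoxide, silyl ethers and allylsilane tolerate the mild aqueous base.

Step 12
Reactants: 16 tert-butyl{[(2R,3S)-3-[(3Z,7E)-10-[(tert-butyldimethylsilyl)oxy]-3-methyl-7-[(trimethylsilyl)methyl]deca-3,7-dien-1-yl]-2-methyloxiran-2-yl]methoxy}diphenylsilane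
Product: 17 12-[(tert-butyldimethylsilyl)oxy]-19-[(tert-butyldiphenylsilyl)oxy]-13,14,15,16-tetranor-5β-labd-8(17)-en-3β-ol
Conditions: MeAlCl2, CH2Cl2, −78 °C; then aq. NaHCO3
Reagents that add atoms: none
Why: MeAlCl2 binds the epoxide oxygen and the C4–O bond ionises while C5 of the (Z)-C5=C10 olefin attacks C4 from the rear; the C10 cation that develops is intercepted by C9 of the allylsilane, and the β-silyl cation at C8 gives up Me3Si to chloride, leaving the C8=C17 methylene. The closest known reaction type is the Lewis-acid, epoxide-initiated cation–olefin polycyclisation with allylsilane termination. Ring A closes 6-endo with respect to the epoxide and ring B closes 6-endo with respect to the C8=C9 olefin, each through a chair-like transition state. C4 is set by SN2-like inversion of the (2R,3S) epoxide, which places the silyloxymethyl group (cis to C2 on the epoxide) axial on the C20 face and leaves the C3 oxygen equatorial with retention; C5 and C10 are set by antiperiplanar addition across the (Z) olefin, which puts H5 syn to C20 and so gives the cis fusion; C9 is set by the allylsilane geometry, C11 (cis to C7) becoming axial on ring B and syn to C20. The step needs opening at C4 rather than C3 and a stop at the bicycle: the first is secured by the tertiary centre and the bulky, non-chelating silyl ether, the second by the β-silicon effect, which should make loss of silicon faster than proton loss, hydride shift or further cyclisation.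

Step 13
Reactants: 17 12-[(tert-butyldimethylsilyl)oxy]-19-[(tert-butyldiphenylsilyl)oxy]-13,14,15,16-tetranor-5β-labd-8(17)-en-3β-ol
Product: 18 O-{12-[(tert-butyldimethylsilyl)oxy]-19-[(tert-butyldiphenylsilyl)oxy]-13,14,15,16-tetranor-5β-labd-8(17)-en-3β-yl} S-methyl dithiocarbonate
Conditions: NaH, CS2, THF, 0 °C → rt; then MeI
Reagents that add atoms: carbon disulfide, S=C=S; iodomethane, CI
Why: Xanthate formation (first stage of the Barton–McCombie deoxygenation): the sodium alkoxide of the equatorial C3 alcohol adds to CS2 and is S-methylated, with silyl ethers and alkene inert.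

Step 14
Reactants: 18 O-{12-[(tert-butyldimethylsilyl)oxy]-19-[(tert-butyldiphenylsilyl)oxy]-13,14,15,16-tetranor-5β-labd-8(17)-en-3β-yl} S-methyl dithiocarbonate
Product: 19 12-[(tert-butyldimethylsilyl)oxy]-19-[(tert-butyldiphenylsilyl)oxy]-13,14,15,16-tetranor-5β-labd-8(17)-ene
Conditions: Bu3SnH, AIBN (cat.), toluene, 100 °C
Reagents that add atoms: none
Why: Barton–McCombie radical deoxygenation: the stannyl radical adds to the thiocarbonyl, β-scission gives the secondary C3 radical, and this abstracts hydrogen from Bu3SnH; the C3 stereocentre disappears and the remote exocyclic alkene is not engaged.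

Step 15
Reactants: 19 12-[(tert-butyldimethylsilyl)oxy]-19-[(tert-butyldiphenylsilyl)oxy]-13,14,15,16-tetranor-5β-labd-8(17)-ene
Product: 20 13,14,15,16-tetranor-5β-labd-8(17)-ene-12,19-diol
Conditions: Bu4NF, THF, rt → 50 °C
Reagents that add atoms: none
Why: Fluoride cleaves both silyl ethers through Si–F bond formation, the hindered neopentyl TBDPS ether needing gentle warming, without affecting the alkene.

Step 16
Reactants: 20 13,14,15,16-tetranor-5β-labd-8(17)-ene-12,19-diol
Product: 21 12-iodo-13,14,15,16-tetranor-5β-labd-8(17)-en-19-ol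
Conditions: I2, PPh3, imidazole, CH2Cl2, 0 °C
Reagents that add atoms: iodine, II
Why: Appel-type iodination proceeds by SN2 displacement of an alkoxyphosphonium ion, which is feasible at the unhindered C12 carbinol but not at the neopentyl, axial C19 carbinol, so mono-iodination should be site-selective.

Step 17
Reactants: 21 12-iodo-13,14,15,16-tetranor-5β-labd-8(17)-en-19-ol
Product: 22 12-iodo-13,14,15,16-tetranor-5β-labd-8(17)-en-19-al
Conditions: Dess–Martin periodinane, CH2Cl2, rt
Reagents that add atoms: none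
Why: Dess–Martin oxidation converts the neopentyl alcohol to the aldehyde under mild conditions that spare the alkyl iodide and the alkene; the α-carbon is quaternary, so no epimerisation is possible.

Step 18
Reactants: 22 12-iodo-13,14,15,16-tetranor-5β-labd-8(17)-en-19-al
Product: 23 12-iodo-13,14,15,16-tetranor-5β-labd-8(17)-en-19-oic acid
Conditions: NaClO2, NaH2PO4, 2-methyl-2-butene, t-BuOH–H2O, rt
Reagents that add atoms: sodium chlorite, [Na+].[O-]Cl=O
Why: Pinnick oxidation takes the aldehyde to the acid with chlorous acid, while 2-methyl-2-butene scavenges the hypochlorite formed and so protects the exocyclic alkene and the iodide.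

Step 19
Reactants: 23 12-iodo-13,14,15,16-tetranor-5β-labd-8(17)-en-19-oic acid
Product: 24 methyl 12-iodo-13,14,15,16-tetranor-5β-labd-8(17)-en-19-oate
Conditions: Me3SiCHN2, MeOH–toluene, rt
Reagents that add atoms: trimethylsilyldiazomethane, C[Si](C)(C)C=[N+]=[N-]
Why: Diazoalkane esterification alkylates the carboxylate oxygen and is therefore insensitive to the steric hindrance of the axial C19 carboxyl, and the neutral conditions spare the iodide.

Step 20
Reactants: 25 ethyl acetoacetate
Product: 26 ethyl (2E)-3-{[(trifluoromethyl)sulfonyl]oxy}but-2-enoate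
Conditions: Tf2O, aq. Me4NOH, toluene, 5 °C
Reagents that add atoms: trifluoromethanesulfonic anhydride, O=S(=O)(OS(=O)(=O)C(F)(F)F)C(F)(F)F
Why: O-Triflation of the β-keto ester enolate, which with the non-coordinating tetramethylammonium counter-ion reacts from its non-chelated extended geometry and should give the (E) enol triflate, the triflate being trans to the ester.

Step 21
Reactants: 24 methyl 12-iodo-13,14,15,16-tetranor-5β-labd-8(17)-en-19-oate; 26 ethyl (2E)-3-{[(trifluoromethyl)sulfonyl]oxy}but-2-enoate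
Product: 28 15-ethyl 19-methyl (13E)-5β-labda-8(17),13-diene-15,19-dioate, via alkylzinc iodide 27 (not isolated)
Conditions: Zn, LiCl, THF, 40 °C; then 26, Pd(PPh3)4 (cat.), THF, rt
Reagents that add atoms: none
Why: Zinc inserts into the primary C–I bond without attacking the hindered ester, and Negishi coupling with the enol triflate proceeds with retention at the sp2 carbon, so C12 takes the place of the triflate trans to the ester and the (13E) olefin should result.

Step 22
Reactants: 28 15-ethyl 19-methyl (13E)-5β-labda-8(17),13-diene-15,19-dioate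
Product: 29 methyl (13E)-15-hydroxy-5β-labda-8(17),13-dien-19-oate
Conditions: iBu2AlH (2.2 equiv), CH2Cl2, −78 °C
Reagents that add atoms: none
Why: At low temperature iBu2AlH should reduce the unhindered conjugated ethyl ester to the allylic alcohol, while the C19 methyl ester on the quaternary axial position is sterically shielded (chemoselective hydride reduction).

Step 23
Reactants: 29 methyl (13E)-15-hydroxy-5β-labda-8(17),13-dien-19-oate
Product: 30 methyl (13R,14R)-13,14-epoxy-15-hydroxy-5β-labd-8(17)-en-19-oate (CNP0175926.1)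
Conditions: Ti(OiPr)4 (cat.), D-(−)-diethyl tartrate (cat.), t-BuOOH, 4 Å MS, CH2Cl2, −20 °C
Reagents that add atoms: tert-butyl hydroperoxide, CC(C)(C)OO
Why: Sharpless asymmetric epoxidation is directed by the allylic hydroxyl, so the C8=C17 alkene is untouched, and the D-tartrate catalyst should give the (13R,14R) epoxide from the (E)-allylic alcohol by reagent control, independent of the remote ring stereocentres.

Compound list
1 | neryl acetate, (2Z)-3,7-dimethylocta-2,6-dien-1-yl acetate | CC(C)=CCC/C(C)=C\COC(C)=O | starting material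
2 | 6,7-epoxyneryl acetate, (2Z)-5-(3,3-dimethyloxiran-2-yl)-3-methylpent-2-en-1-yl acetate (racemic at the epoxide, not isolated) | CC1(C)OC1CC/C(C)=C\COC(C)=O | intermediate
3 | (2Z)-3-methyl-6-oxohex-2-en-1-yl acetate | O=CCC/C(C)=C\COC(C)=O | intermediate
4 | ethyl 2-[bis(2,2,2-trifluoroethoxy)phosphoryl]propanoate | CCOC(=O)C(C)P(=O)(OCC(F)(F)F)OCC(F)(F)F | starting material
5 | ethyl (2Z,6Z)-8-acetoxy-2,6-dimethylocta-2,6-dienoate | CCOC(=O)/C(C)=C\CC/C(C)=C\COC(C)=O | intermediate
6 | ethyl (2Z,6Z)-8-hydroxy-2,6-dimethylocta-2,6-dienoate | CCOC(=O)/C(C)=C\CC/C(C)=C\CO | intermediate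
7 | ethyl (2Z,6Z)-2,6-dimethyl-8-oxoocta-2,6-dienoate | CCOC(=O)/C(C)=C\CC/C(C)=C\C=O | intermediate
8 | ethyl (2Z,6Z)-2,6-dimethylnona-2,6,8-trienoate | CCOC(=O)/C(C)=C\CC/C(C)=C\C=C | intermediate
9 | (2Z,6Z)-2,6-dimethylnona-2,6,8-trien-1-ol | OC/C(C)=C\CC/C(C)=C\C=C | intermediate
10 | [(2R,3S)-2-methyl-3-[(3Z)-3-methylhexa-3,5-dien-1-yl]oxiran-2-yl]methanol | OC[C@@]1(C)O[C@H]1CC/C(C)=C\C=C | intermediate
11 | tert-butyl{[(2R,3S)-2-methyl-3-[(3Z)-3-methylhexa-3,5-dien-1-yl]oxiran-2-yl]methoxy}diphenylsilane | CC(C)(C)[Si](c1ccccc1)(c1ccccc1)OC[C@@]1(C)O[C@H]1CC/C(C)=C\C=C | intermediate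
12 | 3-[(tert-butyldimethylsilyl)oxy]propanal | O=CCCO[Si](C)(C)C(C)(C)C | starting material
13 | tert-butyl[(4,4-dibromobut-3-en-1-yl)oxy]dimethylsilane | BrC(Br)=CCCO[Si](C)(C)C(C)(C)C | intermediate
14 | {[(3Z)-4-bromo-5-(trimethylsilyl)pent-3-en-1-yl]oxy}(tert-butyl)dimethylsilane (Br cis to the CH2CH2O chain) | C[Si](C)(C)C/C(Br)=C/CCO[Si](C)(C)C(C)(C)C | intermediate
15 | alkyl-9-BBN borane from 11, boron on C7 (not isolated) | CC(C)(C)[Si](c1ccccc1)(c1ccccc1)OC[C@@]1(C)O[C@H]1CC/C(C)=C\CCB1C2CCCC1CCC2 | intermediate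
16 | tert-butyl{[(2R,3S)-3-[(3Z,7E)-10-[(tert-butyldimethylsilyl)oxy]-3-methyl-7-[(trimethylsilyl)methyl]deca-3,7-dien-1-yl]-2-methyloxiran-2-yl]methoxy}diphenylsilane (C1 cis to C6, C7 cis to C11) | CC(C)(C)[Si](c1ccccc1)(c1ccccc1)OC[C@@]1(C)O[C@H]1CC/C(C)=C\CC/C(C[Si](C)(C)C)=C\CCO[Si](C)(C)C(C)(C)C | intermediate
17 | 12-[(tert-butyldimethylsilyl)oxy]-19-[(tert-butyldiphenylsilyl)oxy]-13,14,15,16-tetranor-5β-labd-8(17)-en-3β-ol (cis-fused; H5, C20, C19, the C9 chain and 3-OH all β) | C=C1CC[C@H]2[C@](C)(CC[C@H](O)[C@]2(C)CO[Si](c3ccccc3)(c3ccccc3)C(C)(C)C)[C@H]1CCO[Si](C)(C)C(C)(C)C | intermediate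
18 | 3β-O-(methylsulfanylthiocarbonyl) derivative (xanthate) of 17 | C=C1CC[C@H]2[C@](C)(CC[C@H](OC(=S)SC)[C@]2(C)CO[Si](c3ccccc3)(c3ccccc3)C(C)(C)C)[C@H]1CCO[Si](C)(C)C(C)(C)C | intermediate
19 | 12-[(tert-butyldimethylsilyl)oxy]-19-[(tert-butyldiphenylsilyl)oxy]-13,14,15,16-tetranor-5β-labd-8(17)-ene | C=C1CC[C@H]2[C@](C)(CCC[C@]2(C)CO[Si](c3ccccc3)(c3ccccc3)C(C)(C)C)[C@H]1CCO[Si](C)(C)C(C)(C)C | intermediate
20 | 13,14,15,16-tetranor-5β-labd-8(17)-ene-12,19-diol | C=C1CC[C@H]2[C@](C)(CCC[C@]2(C)CO)[C@H]1CCO | intermediate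
21 | 12-iodo-13,14,15,16-tetranor-5β-labd-8(17)-en-19-ol | C=C1CC[C@H]2[C@](C)(CCC[C@]2(C)CO)[C@H]1CCI | intermediate
22 | 12-iodo-13,14,15,16-tetranor-5β-labd-8(17)-en-19-al | C=C1CC[C@H]2[C@](C)(CCC[C@]2(C)C=O)[C@H]1CCI | intermediate
23 | 12-iodo-13,14,15,16-tetranor-5β-labd-8(17)-en-19-oic acid | C=C1CC[C@H]2[C@](C)(CCC[C@]2(C)C(=O)O)[C@H]1CCI | intermediate
24 | methyl 12-iodo-13,14,15,16-tetranor-5β-labd-8(17)-en-19-oate | C=C1CC[C@H]2[C@](C)(CCC[C@]2(C)C(=O)OC)[C@H]1CCI | intermediate
25 | ethyl acetoacetate | CCOC(=O)CC(C)=O | starting material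
26 | ethyl (2E)-3-{[(trifluoromethyl)sulfonyl]oxy}but-2-enoate (triflate trans to the ester) | CCOC(=O)/C=C(/OS(=O)(=O)C(F)(F)F)C | intermediate
27 | alkylzinc iodide from 24, zinc on C12 (not isolated) | C=C1CC[C@H]2[C@](C)(CCC[C@]2(C)C(=O)OC)[C@H]1CC[Zn]I | intermediate
28 | 15-ethyl 19-methyl (13E)-5β-labda-8(17),13-diene-15,19-dioate | C=C1CC[C@H]2[C@](C)(CCC[C@]2(C)C(=O)OC)[C@H]1CC/C(C)=C/C(=O)OCC | intermediate
29 | methyl (13E)-15-hydroxy-5β-labda-8(17),13-dien-19-oate | C=C1CC[C@H]2[C@](C)(CCC[C@]2(C)C(=O)OC)[C@H]1CC/C(C)=C/CO | intermediate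
30 | methyl (13R,14R)-13,14-epoxy-15-hydroxy-5β-labd-8(17)-en-19-oate, CNP0175926.1 | C=C1CC[C@H]2[C@](C)(CCC[C@]2(C)C(=O)OC)[C@H]1CC[C@@]1(C)O[C@@H]1CO | target

Total step count: 23 steps. Longest linear sequence: 20 steps (1–8, 11–19, 21–23).

Steps most likely to fail

Step 12. The cascade may stop after ring A, the C10 cation being lost by deprotonation or chloride capture before the allylsilane can fold into the chair that carries the C9 chain axially. Initiation may also be diverted to a 1,2-hydride shift (C3 ketone), because the C19 oxygen destabilises charge at C4. The fallback sets out from 9 and returns at 19; it replaces the epoxide trigger by a seleniranium ion, which forms with anchimeric assistance and is removed in one step. Compound 9 is epoxidised with the antipodal catalyst (Ti(OiPr)4, L-(+)-diethyl tartrate, t-BuOOH) to the enantiomeric epoxy alcohol F1, silylated (TBDPSCl, imidazole) to the silyl ether F2, hydroborated (9-BBN) to the borane F3 and coupled with 14 as in step 11 to the enantiomeric-epoxide precursor F4. Sodium phenylselenolate (PhSeSePh, NaBH4, EtOH) opens the epoxide at C3 with inversion to the β-hydroxy selenide F5. A Lewis acid (BF3·OEt2, CH2Cl2, −78 °C) ionises the tertiary C4–OH with rear-side participation of selenium. After two inversions from the antipodal epoxide the seleniranium ion has the same facial sense as the epoxide of 16, so the same antiperiplanar addition across the (Z)-C5=C10 olefin and the same allylsilane termination should give the 3β-phenylselanyl bicycle F6. Bu3SnH with AIBN then cleaves the C–Se bond to give 19, which also makes steps 13 and 14 unnecessary.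

Step 11. Transmetalation to the hindered trisubstituted vinyl bromide may be slow, which leaves room for protodeboronation of the alkylborane or β-hydride elimination of the alkylpalladium species. The fallback sets out from 15 and returns at 16. The borane 15 is oxidised (NaBO3, THF–H2O) to the primary alcohol F7 and converted (I2, PPh3, imidazole) to the iodide F8. Iodine–lithium exchange (t-BuLi, Et2O, −78 °C) followed by ZnCl2 gives the alkylzinc chloride F9, which is coupled with 14 under Negishi conditions (Pd(PPh3)4, THF) without base to give 16.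

Step 22. Chemoselectivity may be lost, with partial reduction of the C19 methyl ester alongside the enoate. The fallback sets out from 24 and returns at 29; it couples at the alcohol oxidation level so that no reduction is needed. But-2-yn-1-ol is silylated to the TBS ether F10, hydrozirconated (Cp2Zr(H)Cl, syn addition with zirconium on the methyl-bearing carbon) and iodinated to the (E)-vinyl iodide F11. The zinc reagent 27 made from 24 is coupled with F11 (Pd(PPh3)4, THF) to the silyl ether F12, and Bu4NF gives 29.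

Further compounds
F1 | step 12 | [(2S,3R)-2-methyl-3-[(3Z)-3-methylhexa-3,5-dien-1-yl]oxiran-2-yl]methanol | OC[C@]1(C)O[C@@H]1CC/C(C)=C\C=C
F2 | step 12 | tert-butyl{[(2S,3R)-2-methyl-3-[(3Z)-3-methylhexa-3,5-dien-1-yl]oxiran-2-yl]methoxy}diphenylsilane | CC(C)(C)[Si](c1ccccc1)(c1ccccc1)OC[C@]1(C)O[C@@H]1CC/C(C)=C\C=C
F3 | step 12 | alkyl-9-BBN borane from F2, boron on C7 | CC(C)(C)[Si](c1ccccc1)(c1ccccc1)OC[C@]1(C)O[C@@H]1CC/C(C)=C\CCB1C2CCCC1CCC2
F4 | step 12 | (2S,3R)-epoxide enantiomer of precursor 16 | CC(C)(C)[Si](c1ccccc1)(c1ccccc1)OC[C@]1(C)O[C@@H]1CC/C(C)=C\CC/C(C[Si](C)(C)C)=C\CCO[Si](C)(C)C(C)(C)C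
F5 | step 12 | (2S,3S)-β-hydroxy selenide from F4: C4 tertiary alcohol, C3 phenylselanyl | CC(C)(C)[Si](c1ccccc1)(c1ccccc1)OC[C@](C)(O)[C@@H]([Se]c1ccccc1)CC/C(C)=C\CC/C(C[Si](C)(C)C)=C\CCO[Si](C)(C)C(C)(C)C
F6 | step 12 | 12-[(tert-butyldimethylsilyl)oxy]-19-[(tert-butyldiphenylsilyl)oxy]-3β-(phenylselanyl)-13,14,15,16-tetranor-5β-labd-8(17)-ene | C=C1CC[C@H]2[C@](C)(CC[C@H]([Se]c3ccccc3)[C@]2(C)CO[Si](c3ccccc3)(c3ccccc3)C(C)(C)C)[C@H]1CCO[Si](C)(C)C(C)(C)C
F7 | step 11 | (3Z)-6-[(2S,3R)-3-{[(tert-butyldiphenylsilyl)oxy]methyl}-3-methyloxiran-2-yl]-4-methylhex-3-en-1-ol (C7 alcohol) | CC(C)(C)[Si](c1ccccc1)(c1ccccc1)OC[C@@]1(C)O[C@H]1CC/C(C)=C\CCO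
F8 | step 11 | the corresponding C7 iodide | CC(C)(C)[Si](c1ccccc1)(c1ccccc1)OC[C@@]1(C)O[C@H]1CC/C(C)=C\CCI
F9 | step 11 | the corresponding C7 alkylzinc chloride | CC(C)(C)[Si](c1ccccc1)(c1ccccc1)OC[C@@]1(C)O[C@H]1CC/C(C)=C\CC[Zn]Cl
F10 | step 22 | (but-2-yn-1-yloxy)(tert-butyl)dimethylsilane | CC#CCO[Si](C)(C)C(C)(C)C
F11 | step 22 | tert-butyl{[(2E)-3-iodobut-2-en-1-yl]oxy}dimethylsilane | C/C(I)=C\CO[Si](C)(C)C(C)(C)C
F12 | step 22 | methyl (13E)-15-[(tert-butyldimethylsilyl)oxy]-5β-labda-8(17),13-dien-19-oate | C=C1CC[C@H]2[C@](C)(CCC[C@]2(C)C(=O)OC)[C@H]1CC/C(C)=C/CO[Si](C)(C)C(C)(C)C
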